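**Retrosynthetic overview**

- The target is a 4-hydroxy-5-alkoxy-6-methoxyphthalide. The last operations are removal of a silyl group from the chain's tertiary alcohol and closure of the five-membered lactone by reduction of a 2-formylbenzoate.
- The strategy rests on the benzene ring: C4 (OH), C5 (O-chain), C6 (OMe) and C7 (H) lie in a row between C3a (CH2O) and C7a (C=O). This is the pattern a four-carbon diene oxygenated on its first three carbons gives with a two-carbon alkyne carrying CHO and CO2Me.
- Key disconnection: the benzene ring is cut into a 1-silyloxy-1,3-dimethoxy-2-alkoxybuta-1,3-diene and methyl 4-oxobut-2-ynoate, so the three neighbouring oxygens are differentiated by construction.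
- The diene comes from an alkoxyacetate (chain alcohol plus bromoacetic acid) by C-acetylation, O-methylation and γ-enolisation/silylation. The chain alcohol comes from (2E,6E)-farnesol by terminal hydration through bromohydrin, epoxide and hydride opening.
- Ring order: complete side chain first, then the benzene ring (cycloaddition and aromatisation), then the lactone.

Key step: step 13

Remark: methyl 4-hydroxybut-2-ynoate and N-methoxy-N-methylacetamide are taken as purchasable. Racemic centres and enol ether or ketene acetal geometries of intermediates are erased later and are not controlled.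
In the names below, RO- stands for the (2E,6E)-3,7,11-trimethyl-11-(triethylsilyloxy)dodeca-2,6-dien-1-yloxy group.

Step 1
Reactants: 1 (2E,6E)-farnesol
Product: 2 (2E,6E)-farnesyl acetate
Conditions: Ac2O, pyridine, DMAP (cat.), CH2Cl2, 0 °C to rt
Reagents that add atoms: acetic anhydride CC(=O)OC(C)=O
Why: DMAP-catalysed acylation of a primary allylic alcohol; the acetate also lowers the electron density of the 2,3-olefin before the electrophilic bromination.

Step 2
Reactants: 2 (2E,6E)-farnesyl acetate
Product: 3 (2E,6E)-10-bromo-11-hydroxy-3,7,11-trimethyldodeca-2,6-dien-1-yl acetate (racemic)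
Conditions: N-bromosuccinimide, THF/H2O, 0 °C
Reagents that add atoms: N-bromosuccinimide O=C1CCC(=O)N1Br; water O
Why: Terminal-selective bromohydrin formation of a polyprenyl acetate in aqueous THF, where the most exposed trisubstituted olefin is attacked and water opens the bromonium ion at the tertiary carbon; the C10 centre is racemic and later becomes CH2.

Step 3
Reactants: 3 (2E,6E)-10-bromo-11-hydroxy-3,7,11-trimethyldodeca-2,6-dien-1-yl acetate
Product: 5 (2E,6E)-10,11-epoxy-3,7,11-trimethyldodeca-2,6-dien-1-ol (racemic), via epoxy acetate 4 (not isolated)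
Conditions: K2CO3, MeOH, rt
Reagents that add atoms: none
Why: Intramolecular Williamson displacement of bromide by the tertiary alkoxide closes the epoxide, and carbonate-mediated transesterification with methanol then removes the acetate in the same flask.

Step 4
Reactants: 5 (2E,6E)-10,11-epoxy-3,7,11-trimethyldodeca-2,6-dien-1-ol
Product: 6 (2E,6E)-3,7,11-trimethyldodeca-2,6-diene-1,11-diol
Conditions: LiAlH4, THF, 0 °C to rt; aq. NaOH work-up
Reagents that add atoms: none
Why: SN2 opening of the trisubstituted epoxide by hydride at the less substituted carbon should leave the tertiary alcohol, and the isolated trisubstituted olefins are inert to LiAlH4 at this temperature.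

Step 5
Reactants: 6 (2E,6E)-3,7,11-trimethyldodeca-2,6-diene-1,11-diol
Product: 7 (2E,6E)-1,11-bis(triethylsilyloxy)-3,7,11-trimethyldodeca-2,6-diene
Conditions: Et3SiOSO2CF3, 2,6-lutidine, CH2Cl2, -78 to 0 °C
Reagents that add atoms: triethylsilyl trifluoromethanesulfonate CC[Si](CC)(CC)OS(=O)(=O)C(F)(F)F
Why: Silylation with a silyl triflate and a hindered pyridine base is strong enough to cap the tertiary alcohol as well as the primary one.

Step 6
Reactants: 7 (2E,6E)-1,11-bis(triethylsilyloxy)-3,7,11-trimethyldodeca-2,6-diene
Product: 8 (2E,6E)-3,7,11-trimethyl-11-(triethylsilyloxy)dodeca-2,6-dien-1-ol (RO-H)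
Conditions: pyridinium p-toluenesulfonate (cat.), MeOH/CH2Cl2, 0 °C
Reagents that add atoms: none
Why: Acid-catalysed methanolysis of silyl ethers is governed by steric access, so the primary allylic triethylsilyl ether should be cleaved much faster than the tertiary one.

Step 7
Reactants: 8 (2E,6E)-3,7,11-trimethyl-11-(triethylsilyloxy)dodeca-2,6-dien-1-ol; 9 bromoacetic acid
Product: 10 2-(RO)acetic acid
Conditions: NaH (3 equiv), THF, 0 to 50 °C; aq. citric acid to pH 4, 0 °C
Reagents that add atoms: none
Why: Williamson ether synthesis in which the sodium alkoxide of 8 displaces bromide from the carboxylate salt of 9, which cannot be acylated by the alkoxide; the oxygen of 8 becomes the future aryl ether oxygen, so the allylic C-O bond is never made by substitution at the allylic carbon.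

Step 8
Reactants: 10 2-(RO)acetic acid
Product: 11 methyl 2-(RO)acetate
Conditions: MeI, K2CO3, DMF, rt
Reagents that add atoms: iodomethane CI
Why: SN2 O-alkylation of the carboxylate under weakly basic conditions that leave the tertiary silyl ether and the olefins untouched.

Step 9
Reactants: 11 methyl 2-(RO)acetate; 12 N-methoxy-N-methylacetamide
Product: 15 methyl 3-oxo-2-(RO)butanoate (racemic), via lithium ester enolate 13 (not isolated), via tetrahedral lithium adduct 14 (not isolated)
Conditions: LiN(SiMe3)2 (2 equiv), THF, -78 °C; 12 (3 equiv), -78 °C; AcOH quench at -78 °C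
Reagents that add atoms: none
Why: Crossed Claisen-type acylation of a lithium ester enolate by a Weinreb amide, in which the chelated tetrahedral adduct survives until the cold quench so the β-keto ester never meets enolate, and the constant -78 °C should hold back the [2,3]-Wittig shift of the α-allyloxy enolate; the new centre is racemic and becomes sp2 in the next step.

Step 10
Reactants: 15 methyl 3-oxo-2-(RO)butanoate
Product: 16 methyl 3-methoxy-2-(RO)but-2-enoate (E/Z mixture)
Conditions: Cs2CO3, Me2SO4, DMF, 0 °C to rt
Reagents that add atoms: dimethyl sulfate COS(=O)(=O)OC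
Why: O-alkylation of an ambident β-keto ester enolate, favoured by the large cesium counter-ion, the dipolar aprotic solvent, the hard electrophile and the fully substituted α-carbon; both geometries are carried on.

Step 11
Reactants: 16 methyl 3-methoxy-2-(RO)but-2-enoate
Product: 18 1,3-dimethoxy-2-(RO)-1-(trimethylsilyloxy)buta-1,3-diene, via lithium dienolate 17 (not isolated)
Conditions: LiN(iPr)2, THF, -78 °C; Me3SiCl, -78 to 0 °C; pentane, filtration under Ar, used at once
Reagents that add atoms: chlorotrimethylsilane C[Si](C)(C)Cl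
Why: Vinylogous (γ) deprotonation of a β-alkoxy enoate and O-silylation of the dienolate is the standard entry to Brassard-type dienes; the former C2=C3 double bond becomes a single bond, so both isomers of 16 should converge on the same diene.

Step 12
Reactants: 19 methyl 4-hydroxybut-2-ynoate
Product: 20 methyl 4-oxobut-2-ynoate
Conditions: activated MnO2, CH2Cl2, rt; filtered through Celite, solution used directly
Reagents that add atoms: none
Why: MnO2 oxidation of a propargylic alcohol stops at the aldehyde, and a simple filtration delivers the sensitive ynal without aqueous handling.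

Step 13
Reactants: 18 1,3-dimethoxy-2-(RO)-1-(trimethylsilyloxy)buta-1,3-diene; 20 methyl 4-oxobut-2-ynoate
Product: 22 methyl 2-formyl-3-hydroxy-5-methoxy-4-(RO)benzoate, via cyclohexadiene silyl methyl ketal 21 (not isolated)
Conditions: 20 (1.5 equiv), CH2Cl2, -78 °C to rt; then 10% aq. citric acid, THF, 0 °C
Reagents that add atoms: none
Why: This is a thermal normal-demand Diels-Alder reaction expected to run asynchronously, like a Michael addition followed by ring closure: the CH2 end of diene 18, which receives the push of the donor oxygens at C1 and C3, bonds to the alkyne carbon β to the formyl group (the ester-bearing one), and the ketene acetal carbon then bonds to the formyl-bearing carbon. The closest known reaction type is the benzannulation of 1-alkoxy-1-silyloxy-3-alkoxybutadienes with acetylenic esters and ketones, which aromatise by loss of the ketal substituents. The six-membered carbocycle is closed by the [4+2] cycloaddition itself (new bonds C7-C7a and C4-C3a in phthalide numbering); mild acid then cleaves the O-Si bond of ketal 21, methanol leaves, and the cyclohexadienone tautomerises to the benzene ring, whose new OH sits next to the formyl group and is hydrogen-bonded to it. The only stereocentre formed, the ketal carbon of 21, is racemic and vanishes on aromatisation, so no stereocontrol is needed. The step needs regioselectivity, which rests on the formyl group being a stronger acceptor than the ester so that the larger LUMO coefficient lies on the ester-bearing carbon, and chemoselectivity for the triple bond over the aldehyde C=O, which is sought by leaving out any Lewis acid. The temperature stays at or below rt, where a [3,3] shift of the allyl vinyl ether unit of 18 (it would have to join two fully substituted carbons) and reaction of the remote trisubstituted olefins should not compete.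

Step 14
Reactants: 22 methyl 2-formyl-3-hydroxy-5-methoxy-4-(RO)benzoate
Product: 24 4-hydroxy-6-methoxy-5-(RO)isobenzofuran-1(3H)-one, via hydroxymethyl benzoate 23 (not isolated)
Conditions: NaBH4, MeOH/THF, 0 °C; then AcOH to pH 5, rt
Reagents that add atoms: none
Why: NaBH4 reduces the aryl aldehyde but not the ester, and the resulting benzylic alcohol ortho to the methyl ester should close the five-membered lactone by intramolecular acyl substitution (phthalide formation), completed by the mildly acidic work-up.

Step 15
Reactants: 24 4-hydroxy-6-methoxy-5-(RO)isobenzofuran-1(3H)-one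
Product: 25 Farnesylemefuranone E
Conditions: Bu4NF, AcOH (1:1), THF, 0 °C to rt
Reagents that add atoms: none
Why: Fluoride-driven cleavage of the tertiary triethylsilyl ether, buffered with acetic acid so that the phenol, the lactone and the allylic aryl ether are not exposed to strong base or acid.

**Compound list**

1 | (2E,6E)-farnesol | CC(C)=CCC/C(C)=C/CC/C(C)=C/CO | starting material
2 | (2E,6E)-farnesyl acetate | CC(C)=CCC/C(C)=C/CC/C(C)=C/COC(C)=O | intermediate
3 | (2E,6E)-10-bromo-11-hydroxy-3,7,11-trimethyldodeca-2,6-dien-1-yl acetate (racemic) | CC(=O)OC/C=C(\C)CC/C=C(\C)CCC(Br)C(C)(C)O | intermediate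
4 | (2E,6E)-10,11-epoxy-3,7,11-trimethyldodeca-2,6-dien-1-yl acetate (racemic, not isolated) | CC(=O)OC/C=C(\C)CC/C=C(\C)CCC1OC1(C)C | intermediate
5 | (2E,6E)-10,11-epoxy-3,7,11-trimethyldodeca-2,6-dien-1-ol (racemic) | OC/C=C(\C)CC/C=C(\C)CCC1OC1(C)C | intermediate
6 | (2E,6E)-3,7,11-trimethyldodeca-2,6-diene-1,11-diol | OC/C=C(\C)CC/C=C(\C)CCCC(C)(C)O | intermediate
7 | (2E,6E)-1,11-bis(triethylsilyloxy)-3,7,11-trimethyldodeca-2,6-diene | CC[Si](CC)(CC)OC/C=C(\C)CC/C=C(\C)CCCC(C)(C)O[Si](CC)(CC)CC | intermediate
8 | (2E,6E)-3,7,11-trimethyl-11-(triethylsilyloxy)dodeca-2,6-dien-1-ol (RO-H) | OC/C=C(\C)CC/C=C(\C)CCCC(C)(C)O[Si](CC)(CC)CC | intermediate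
9 | bromoacetic acid | OC(=O)CBr | starting material
10 | 2-(RO)acetic acid | OC(=O)COC/C=C(\C)CC/C=C(\C)CCCC(C)(C)O[Si](CC)(CC)CC | intermediate
11 | methyl 2-(RO)acetate | COC(=O)COC/C=C(\C)CC/C=C(\C)CCCC(C)(C)O[Si](CC)(CC)CC | intermediate
12 | N-methoxy-N-methylacetamide | CON(C)C(C)=O | starting material
13 | lithium enolate of methyl 2-(RO)acetate (not isolated) | [Li+].[O-]C(OC)=COC/C=C(\C)CC/C=C(\C)CCCC(C)(C)O[Si](CC)(CC)CC | intermediate
14 | lithium salt of methyl 3-hydroxy-3-[methoxy(methyl)amino]-2-(RO)butanoate, the tetrahedral adduct (not isolated) | [Li+].[O-]C(C)(N(C)OC)C(OC/C=C(\C)CC/C=C(\C)CCCC(C)(C)O[Si](CC)(CC)CC)C(=O)OC | intermediate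
15 | methyl 3-oxo-2-(RO)butanoate (racemic) | COC(=O)C(OC/C=C(\C)CC/C=C(\C)CCCC(C)(C)O[Si](CC)(CC)CC)C(C)=O | intermediate
16 | methyl 3-methoxy-2-(RO)but-2-enoate (E/Z mixture) | COC(=O)C(OC/C=C(\C)CC/C=C(\C)CCCC(C)(C)O[Si](CC)(CC)CC)=C(C)OC | intermediate
17 | lithium dienolate of 16 (not isolated) | [Li+].[O-]C(OC)=C(OC/C=C(\C)CC/C=C(\C)CCCC(C)(C)O[Si](CC)(CC)CC)C(=C)OC | intermediate
18 | 1,3-dimethoxy-2-(RO)-1-(trimethylsilyloxy)buta-1,3-diene | C=C(OC)C(OC/C=C(\C)CC/C=C(\C)CCCC(C)(C)O[Si](CC)(CC)CC)=C(OC)O[Si](C)(C)C | intermediate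
19 | methyl 4-hydroxybut-2-ynoate | COC(=O)C#CCO | starting material
20 | methyl 4-oxobut-2-ynoate | COC(=O)C#CC=O | intermediate
21 | methyl 2-formyl-3,5-dimethoxy-4-(RO)-3-(trimethylsilyloxy)cyclohexa-1,4-diene-1-carboxylate (racemic, not isolated) | COC(=O)C1=C(C=O)C(OC)(O[Si](C)(C)C)C(OC/C=C(\C)CC/C=C(\C)CCCC(C)(C)O[Si](CC)(CC)CC)=C(OC)C1 | intermediate
22 | methyl 2-formyl-3-hydroxy-5-methoxy-4-(RO)benzoate | COC(=O)c1cc(OC)c(OC/C=C(\C)CC/C=C(\C)CCCC(C)(C)O[Si](CC)(CC)CC)c(O)c1C=O | intermediate
23 | methyl 3-hydroxy-2-(hydroxymethyl)-5-methoxy-4-(RO)benzoate (not isolated) | COC(=O)c1cc(OC)c(OC/C=C(\C)CC/C=C(\C)CCCC(C)(C)O[Si](CC)(CC)CC)c(O)c1CO | intermediate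
24 | 4-hydroxy-6-methoxy-5-(RO)isobenzofuran-1(3H)-one | COc1cc2c(c(O)c1OC/C=C(\C)CC/C=C(\C)CCCC(C)(C)O[Si](CC)(CC)CC)COC2=O | intermediate
25 | Farnesylemefuranone E, 4-hydroxy-5-[(2E,6E)-11-hydroxy-3,7,11-trimethyldodeca-2,6-dienyloxy]-6-methoxyisobenzofuran-1(3H)-one | COc1cc2c(c(O)c1OC/C=C(\C)CC/C=C(\C)CCCC(C)(C)O)COC2=O | target

**Count**

Total step count: 15. Longest linear sequence: 14 (steps 1 to 11 and 13 to 15, from farnesol); step 12 is a one-step branch.

**Steps most likely to fail**

1. Step 13 (cycloaddition and aromatisation).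
   - What may go wrong: the silyl ketene acetal end of the diene may add to the aldehyde carbonyl (aldol-type addition or oxa-cycloaddition) instead of across the triple bond. The orientation of addition may be incompletely controlled because both alkyne carbons carry an acceptor. The diene may be protodesilylated before it reacts.
   - Fallback, setting out from 18 and returning at 24: the diene is combined with dimethyl but-2-ynedioate (toluene, rt to 50 °C), a symmetrical dienophile without an aldehyde, to give dimethyl 3,5-dimethoxy-4-(RO)-3-(trimethylsilyloxy)cyclohexa-1,4-diene-1,2-dicarboxylate F1. The same citric acid work-up should aromatise it to dimethyl 3-hydroxy-5-methoxy-4-(RO)phthalate F2. LiOH in THF/H2O (0 °C to rt) should hydrolyse only the ester remote from the phenoxide, since the other ester is flanked on both sides and conjugated to the phenoxide, giving 3-hydroxy-5-methoxy-2-(methoxycarbonyl)-4-(RO)benzoic acid F3. LiBH4 in THF (0 °C to rt) reduces the remaining ester but not the carboxylate, giving 3-hydroxy-2-(hydroxymethyl)-5-methoxy-4-(RO)benzoic acid F4, which should lactonise on acidification to pH 3 to 4 to the silyl-protected phthalide 24.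

2. Step 9 (acylation with the Weinreb amide).
   - What may go wrong: proton transfer from the acetyl group of the amide to the ester enolate would return unreacted ester. Warming to force the addition would open the [2,3]-Wittig pathway of the α-allyloxy enolate.
   - Fallback, setting out from 11 and returning at 15: the enolate (LiN(iPr)2, THF, -78 °C) is trapped with acetaldehyde, an addition that is fast at -78 °C, to give methyl 3-hydroxy-2-(RO)butanoate F5 as a diastereomer mixture. Oxidation with Dess-Martin periodinane (NaHCO3, CH2Cl2, 0 °C to rt) then gives β-keto ester 15.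

3. Step 10 (O-methylation of the β-keto ester).
   - What may go wrong: competing C-methylation at the α-carbon, or a sigmatropic shift of the allyloxy-substituted enolate, would consume material before the enol ether forms.
   - Fallback, setting out from 15 and returning at 22: the keto ester is silylated (Me3SiCl, Et3N, THF, rt) to methyl 2-(RO)-3-(trimethylsilyloxy)but-2-enoate F6. γ-Deprotonation and silylation (LiN(iPr)2, Me3SiCl, THF, -78 °C) give 1-methoxy-2-(RO)-1,3-bis(trimethylsilyloxy)buta-1,3-diene F7. Cycloaddition with ynal 20 (CH2Cl2, -78 °C to rt) gives methyl 2-formyl-3-methoxy-4-(RO)-3,5-bis(trimethylsilyloxy)cyclohexa-1,4-diene-1-carboxylate F8, and citric acid work-up should give methyl 2-formyl-3,5-dihydroxy-4-(RO)benzoate F9. The hydroxyl para to the formyl group is not hydrogen-bonded and is the more acidic, so MeI (1 equiv) with KHCO3 in DMF at rt should methylate it alone and give 22; the price is one phenol alkylation.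

**Further compounds**

F1 | step 13 | dimethyl 3,5-dimethoxy-4-(RO)-3-(trimethylsilyloxy)cyclohexa-1,4-diene-1,2-dicarboxylate | COC(=O)C1=C(C(=O)OC)C(OC)(O[Si](C)(C)C)C(OC/C=C(\C)CC/C=C(\C)CCCC(C)(C)O[Si](CC)(CC)CC)=C(OC)C1
F2 | step 13 | dimethyl 3-hydroxy-5-methoxy-4-(RO)phthalate | COC(=O)c1cc(OC)c(OC/C=C(\C)CC/C=C(\C)CCCC(C)(C)O[Si](CC)(CC)CC)c(O)c1C(=O)OC
F3 | step 13 | 3-hydroxy-5-methoxy-2-(methoxycarbonyl)-4-(RO)benzoic acid | OC(=O)c1cc(OC)c(OC/C=C(\C)CC/C=C(\C)CCCC(C)(C)O[Si](CC)(CC)CC)c(O)c1C(=O)OC
F4 | step 13 | 3-hydroxy-2-(hydroxymethyl)-5-methoxy-4-(RO)benzoic acid | OC(=O)c1cc(OC)c(OC/C=C(\C)CC/C=C(\C)CCCC(C)(C)O[Si](CC)(CC)CC)c(O)c1CO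
F5 | step 9 | methyl 3-hydroxy-2-(RO)butanoate (diastereomer mixture) | COC(=O)C(OC/C=C(\C)CC/C=C(\C)CCCC(C)(C)O[Si](CC)(CC)CC)C(C)O
F6 | step 10 | methyl 2-(RO)-3-(trimethylsilyloxy)but-2-enoate | COC(=O)C(OC/C=C(\C)CC/C=C(\C)CCCC(C)(C)O[Si](CC)(CC)CC)=C(C)O[Si](C)(C)C
F7 | step 10 | 1-methoxy-2-(RO)-1,3-bis(trimethylsilyloxy)buta-1,3-diene | C=C(O[Si](C)(C)C)C(OC/C=C(\C)CC/C=C(\C)CCCC(C)(C)O[Si](CC)(CC)CC)=C(OC)O[Si](C)(C)C
F8 | step 10 | methyl 2-formyl-3-methoxy-4-(RO)-3,5-bis(trimethylsilyloxy)cyclohexa-1,4-diene-1-carboxylate | COC(=O)C1=C(C=O)C(OC)(O[Si](C)(C)C)C(OC/C=C(\C)CC/C=C(\C)CCCC(C)(C)O[Si](CC)(CC)CC)=C(O[Si](C)(C)C)C1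
F9 | step 10 | methyl 2-formyl-3,5-dihydroxy-4-(RO)benzoate | COC(=O)c1cc(O)c(OC/C=C(\C)CC/C=C(\C)CCCC(C)(C)O[Si](CC)(CC)CC)c(O)c1C=O
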